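The constant worth carrying from the earlier runs is a ratio, and it can be had without a rate law for the dying catalyst.

| flask | left-handed substrate | right-handed substrate | reagent | precatalyst | impurity | remark | time |
|---|---|---|---|---|---|---|---|
| west | 0.025 M | 0.025 M | 0.055 M | 50 µM | 37 µM | run made earlier |  |
| north-west | 0.038 M | 0.038 M | 0.055 M | 50 µM | 37 µM | run made earlier |  |
| south-west | 0.050 M | 0.050 M | 0.083 M | 50 µM | 37 µM | run made earlier |  |
| flask | 0.050 M | 0.050 M | 0.0550 M | 50 µM | 37 µM |  | 25 min |

- west (time / min: right-handed substrate / %, left-handed substrate / %, left-handed product / %): 3.00: 48.8, 46.7, 3.8; 8.00: 46.8, 42.9, 7.7; 15.0: 46.3, 38.9, 11.3; 25.0: 45.1, 36.9, 13.7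
- north-west (time / min: right-handed substrate / %, left-handed substrate / %, left-handed product / %): 6.00: 47.1, 44.3, 5.5; 12.0: 47.0, 40.9, 8.5; 20.0: 45.0, 38.1, 11.0; 25.0: 45.7, 36.5, 11.8
- south-west (time / min: right-handed substrate / %, left-handed substrate / %, left-handed product / %): 6.00: 47.1, 42.3, 7.5; 12.0: 44.9, 37.8, 13.6; 20.0: 44.0, 34.6, 16.0; 25.0: 42.8, 32.8, 16.7

(scatter of a reading: 0.5 percentage points)

- whether the excess of right-handed substrate over left-handed substrate among what is left of the two reaches 95% by 25 min (yes / no)
- the highest excess of right-handed substrate over left-handed substrate among what is left of the two up to 25 min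

- free catalyst is single-handed; left-handed substrate and right-handed substrate are mirror images of each other, charged as a racemate, each of them at the stated concentration
- the earlier runs were read with a standard deviation of 0.5 percentage points

Taking each substrate as falling first order in itself under the same catalyst and reagent, dividing one rate by the other removes the catalyst and reagent terms, and the integral closes. If depth means the natural logarithm of a substrate's charge over what is left of it, the two depths stand in a constant ratio. Summed over the last readings of the three runs, that ratio reads 2.98; this is the selectivity factor, the depth of the left-handed substrate over that of the right-handed substrate.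

For equal charges of the two substrates, the excess among what is left is the hyperbolic tangent of half the difference of the depths, so 95% needs a difference of 3.66. By my reckoning the left-handed substrate must then fall to 0.405% of its charge, far less than the 65.6% of its charge read at the last reading of the south-west run.

The forecast, holding that “The right-handed substrate reacts about 2.9 times slower”, gave no and 9%.

The flask gives no and 8.96%.

    2 free catalyst → spent catalyst A (k = 460 M⁻¹ s⁻¹)
    free catalyst + impurity → spent catalyst B (k = 22000 M⁻¹ s⁻¹)
    reagent + catalyst intermediate B → free catalyst + right-handed product (k = 66.0 M⁻¹ s⁻¹)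
    free catalyst + right-handed substrate ⇌ catalyst intermediate B (K = 8.50 M⁻¹, k = 8500 M⁻¹ s⁻¹)
    reagent + catalyst intermediate A → free catalyst + left-handed product (k = 180 M⁻¹ s⁻¹)
    free catalyst + left-handed substrate ⇌ catalyst intermediate A (K = 9.10 M⁻¹, k = 2600 M⁻¹ s⁻¹)
    precatalyst → free catalyst (k = 0.0230 s⁻¹)

In the flask, catalyst intermediate A returns 97% of its forward turnover, and this backward run is the main reason that the excess at 25 min stands at 8.96%, where the same flask without it reaches 99.8%. With 76% of the left-handed substrate left, the factor gives 9.18% for this flask. The neighbour with 8.5 × 10⁻⁵ M of precatalyst keeps 65%, for which the factor gives 14.0%, and its simulated top is 13.7%.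

The numbers in the tables are simulated with constants of no real substance, noise included.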